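The methoxy-2H-pyrrole ring is treated as a methyl tetramate whose amino-acid α-carbon is the spiro N,O-ketal carbon, shared by the tetrahydropyran (as C-2, bonded to O-1) and the 2H-pyrrole (bonded to N). The route rests on cutting the bond between the methoxy-bearing carbon and the adjacent ring CH. A Lacey–Dieckmann closure, in which the enolate of an anomeric acetamide attacks the methyl ester on the same carbon, forms the spiro pyrrolidine-2,4-dione in one operation without touching the four stereocentres. The precursor is the ansa-bridged methyl 2-acetamidotetrahydropyran-2-carboxylate with a free pyrrole N–H; the pyrrole stays N-Boc through all electrophilic steps and is unmasked just before the base step.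

Key step: step 13

Remark: positions are cited with pyran numbering (O-1, C-2 = lactone/anomeric/spiro carbon, C-3 pyrrolyl-bearing, C-4 bridge-bearing, C-6 methyl-bearing); the anomeric hydroxyl of 19 and 20 is drawn axial, its configuration being immaterial because C-2 is ionised in step 11.

Step 1
Reactants: 1 (S)-propylene oxide; 2 ethyl propiolate
Product: 3 ethyl (5S)-5-hydroxyhex-2-ynoate
Conditions: 2, n-BuLi, THF, −78 °C; BF3·OEt2; then 1, −78 °C; aq NH4Cl
Reagents that add atoms: none
Why: BF3-promoted epoxide opening by the lithium acetylide occurs by SN2 attack at the unsubstituted CH2, so the (S) centre of 1 is untouched and becomes C-6 of the pyran.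

Step 2
Reactants: 3 ethyl (5S)-5-hydroxyhex-2-ynoate
Product: 5 (S)-parasorbic acid [(6S)-6-methyl-5,6-dihydro-2H-pyran-2-one], via Z-hydroxy enoate 4 (not isolated)
Conditions: H2 (1 atm), Lindlar catalyst, quinoline, EtOAc, rt; then TsOH (cat.), rt
Reagents that add atoms: none
Why: Lindlar semi-hydrogenation gives the Z-enoate, whose cis-disposed hydroxyl and ester lactonise under acid catalysis; no stereocentre is involved.

Step 3
Reactants: 5 (S)-parasorbic acid
Product: 7 (6S)-3-bromo-6-methyl-5,6-dihydro-2H-pyran-2-one, via 3,4-dibromo lactone 6 (not isolated)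
Conditions: Br2, CH2Cl2, 0 °C; then Et3N, 0 °C to rt
Reagents that add atoms: bromine, BrBr
Why: Bromine addition followed by amine-induced loss of HBr (the acidic H-3 is removed, bromide leaves from C-4) is the standard addition–elimination α-bromination of a conjugated lactone.

Step 4
Reactants: 7 (6S)-3-bromo-6-methyl-5,6-dihydro-2H-pyran-2-one; 8 [1-(tert-butoxycarbonyl)pyrrol-2-yl]boronic acid
Product: 9 tert-butyl 2-[(6S)-6-methyl-2-oxo-5,6-dihydro-2H-pyran-3-yl]-1H-pyrrole-1-carboxylate
Conditions: XPhos Pd G3 (2 mol %), K3PO4 (0.5 M aq), THF, rt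
Reagents that add atoms: none
Why: Suzuki–Miyaura coupling of an α-bromo enoate undergoes fast oxidative addition, and a rapid precatalyst at room temperature should outrun protodeboronation of the pyrrolylboronic acid while the mild base spares the lactone.

Step 5
Reactants: 9 tert-butyl 2-[(6S)-6-methyl-2-oxo-5,6-dihydro-2H-pyran-3-yl]-1H-pyrrole-1-carboxylate; 10 but-3-en-1-ylmagnesium bromide
Product: 12 tert-butyl 2-[(3S,4S,6S)-4-(but-3-en-1-yl)-6-methyl-2-oxotetrahydro-2H-pyran-3-yl]-1H-pyrrole-1-carboxylate, via silyl ketene acetal 11 (not isolated)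
Conditions: CuBr·SMe2 (10 mol %), TMSCl, THF, −78 °C; 1 M HCl; then DBU (cat.), CH2Cl2, rt
Reagents that add atoms: none
Why: TMSCl-accelerated copper-catalysed conjugate addition delivers the butenyl group to C-4 anti to the C-6 methyl (axial attack on the half-chair), and base equilibration of the acidic H-3 then places the pyrrole trans to the new chain (thermodynamic control), so C-4 and C-3 are both set from C-6.

Step 6
Reactants: 12 tert-butyl 2-[(3S,4S,6S)-4-(but-3-en-1-yl)-6-methyl-2-oxotetrahydro-2H-pyran-3-yl]-1H-pyrrole-1-carboxylate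
Product: 13 tert-butyl 2-bromo-5-[(3S,4S,6S)-4-(but-3-en-1-yl)-6-methyl-2-oxotetrahydro-2H-pyran-3-yl]-1H-pyrrole-1-carboxylate
Conditions: NBS, THF, −78 °C
Reagents that add atoms: N-bromosuccinimide, O=C1CCC(=O)N1Br
Why: Electrophilic bromination of an N-Boc pyrrole takes place at the only free α-position, and at −78 °C the pyrrole should react far faster than the terminal alkene.

Step 7
Reactants: 13 the 5-bromopyrrole lactone; 14 pent-4-en-1-ylzinc bromide
Product: 15 tert-butyl 2-[(3S,4S,6S)-4-(but-3-en-1-yl)-6-methyl-2-oxotetrahydro-2H-pyran-3-yl]-5-(pent-4-en-1-yl)-1H-pyrrole-1-carboxylate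
Conditions: Pd(OAc)2 (5 mol %), SPhos, THF, rt
Reagents that add atoms: none
Why: Negishi sp2–sp3 coupling of the 2-bromopyrrole with a primary alkylzinc halide is used because the organozinc is too weakly basic to enolise the lactone.

Step 8
Reactants: 15 the diene lactone
Product: 17 N-Boc ansa lactone [(3S,4S,6S)-6-methyltetrahydro-2H-pyran-2-one, C-3 bonded to C-2 of the 1-Boc-pyrrole, C-4 joined to pyrrole C-5 by a (CH2)7 chain], via macrocyclic alkene 16 (not isolated)
Conditions: Grubbs II (10 mol %), CH2Cl2 (1 mM), 40 °C; then Pd/C, H2 (1 atm), rt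
Reagents that add atoms: none
Why: Ring-closing metathesis at high dilution closes the 12-membered ansa ring from two terminal alkenes held gauche by the trans-3,4-disubstituted lactone, and hydrogenation in the same flask saturates the new alkene (either geometry serves) without reducing the N-Boc pyrrole.

Step 9
Reactants: 17 N-Boc ansa lactone; 18 tris(methylthio)methane
Product: 19 (2R,3S,4S,6S)-2-hydroxy-2-[tris(methylsulfanyl)methyl] ansa pyran (N-Boc pyrrole)
Conditions: 18, n-BuLi, THF, −78 °C; then 17, −78 °C; AcOH quench at −78 °C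
Reagents that add atoms: none
Why: The soft tris(methylthio)methyl anion, a carboxyl anion equivalent, adds 1,2 to the lactone carbonyl and the adduct rests as the cyclic hemiketal, with the cold acidic quench preventing retro-addition and carbamate migration.

Step 10
Reactants: 19 the orthothioester hemiketal
Product: 20 methyl (2R,3S,4S,6S)-2-hydroxy ansa pyran-2-carboxylate (N-Boc pyrrole)
Conditions: HgCl2, HgO, MeOH–H2O (12:1), rt
Reagents that add atoms: methanol, CO; water, O
Why: Thiophile-assisted ionisation of the three C–S bonds in aqueous methanol converts the orthothioester into the methyl ester, HgO buffering the acid so that the carbamate and the hemiketal survive.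

Step 11
Reactants: 20 the 2-ulosonate hemiketal; 21 azidotrimethylsilane
Product: 22 methyl (2R,3S,4S,6S)-2-azido ansa pyran-2-carboxylate (N-Boc pyrrole)
Conditions: 21 (4 equiv), TMSOTf (0.2 equiv), CH2Cl2, −40 to 0 °C
Reagents that add atoms: none
Why: Lewis-acid ionisation of the tertiary anomeric hydroxyl gives the 2-methoxycarbonyl oxocarbenium ion, which azide traps (anomeric azidation of a 2-ulosonate) along the axial trajectory of the chair in which the ansa bridge keeps C-3 and C-4 equatorial, giving the anomerically stabilised axial C–N bond cis to the C-3 pyrrole, while the electron-poor N-Boc pyrrole stays out of the cation chemistry.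

Step 12
Reactants: 22 the N-Boc azido ester; 23 thioacetic acid
Product: 25 methyl (2R,3S,4S,6S)-2-acetamido ansa pyran-2-carboxylate (free pyrrole N–H), via free N–H azide 24 (not isolated)
Conditions: NaOMe (cat.), MeOH, rt; then 23, 2,6-lutidine, 60 °C
Reagents that add atoms: none
Why: Catalytic methoxide removes the pyrrole carbamate by transacylation to methanol, and the thioacid–azide amidation then turns the azide directly into the acetamide through a thiatriazoline that loses N2 and sulfur, so no free anomeric amine forms and C-2 keeps its configuration.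

Step 13
Reactants: 25 methyl (2R,3S,4S,6S)-2-acetamido ansa pyran-2-carboxylate
Product: 26 spiro pyrrolidine-2,4-dione (tetramic acid; spiro carbon R)
Conditions: LDA (4.5 equiv), THF, −78 to 0 °C; aq NH4Cl
Reagents that add atoms: none
Why: LDA removes the pyrrole and amide N–H protons and then an acetyl C–H; the amide enolate carbon attacks the methyl ester on C-2, methoxide leaves, and the new 1,3-dicarbonyl stays as its enolate until work-up, which is the Lacey–Dieckmann tetramic acid synthesis (an intramolecular Claisen condensation of an N-acetyl α-amino ester). The five-membered ring closes in the 5-exo-trig mode, the enolate carbon adding to the exocyclic ester carbonyl. No stereocentre is formed, so the step needs only chemoselective C-acylation and retention at C-2. The ester is activated by its α-oxygen and α-nitrogen and cannot enolise because C-2 is quaternary, and an N-acylpyrrole formed by the pyrrolide would itself be an acyl donor leading to the same product. C-2 bears no hydrogen, and if the amidate opens the pyran to an N-acylimine the reclosure is reversible and should favour the isomer with the axial C–N bond.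

Step 14
Reactants: 26 spiro tetramic acid
Product: 27 spiro 4-methoxy-1,5-dihydro-2H-pyrrol-2-one (methyl tetramate)
Conditions: MeOH, PPh3, DIAD, THF, 0 °C to rt
Reagents that add atoms: methanol, CO
Why: Mitsunobu alkylation selects the acidic enol of the tetramic acid (pKa about 6) and gives the 4-O-methyl vinylogous ester, the lactam and pyrrole N–H being too weakly acidic to react.

Step 15
Reactants: 27 spiro methyl tetramate
Product: 28 spiro 3-methoxy-2H-pyrrol-5-yl trifluoromethanesulfonate (imidoyl triflate)
Conditions: Tf2O, 2,6-di-tert-butyl-4-methylpyridine, CH2Cl2, −78 to 0 °C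
Reagents that add atoms: triflic anhydride, O=S(=O)(C(F)(F)F)OS(=O)(=O)C(F)(F)F
Why: Lactam O-triflation gives the imidoyl triflate, stabilised as a vinylogous imidate by the 3-methoxy group, and at −78 °C with a hindered base the lactam oxygen should react much faster than the β-carbons of the 2,5-dialkylpyrrole.

Step 16
Reactants: 28 imidoyl triflate; 8 [1-(tert-butoxycarbonyl)pyrrol-2-yl]boronic acid
Product: 30 premarineosin A, via N-Boc bipyrrole 29 (not isolated)
Conditions: Pd(PPh3)4 (5 mol %), K2CO3 (2 M aq), 1,4-dioxane, 80 °C; then NaOMe (cat.), MeOH, rt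
Reagents that add atoms: none
Why: Suzuki–Miyaura coupling of the imidoyl triflate with the 2-pyrrolylboronic acid forms the bipyrrole C–C bond, and methoxide then cleaves the remaining carbamate by transacylation; no stereocentre is involved.

Compound list
1 | (S)-propylene oxide | C[C@H]1CO1 | starting material
2 | ethyl propiolate | C#CC(=O)OCC | starting material
3 | ethyl (5S)-5-hydroxyhex-2-ynoate | CCOC(=O)C#CC[C@H](C)O | intermediate
4 | ethyl (2Z,5S)-5-hydroxyhex-2-enoate | CCOC(=O)/C=C\C[C@H](C)O | intermediate
5 | (S)-parasorbic acid, (6S)-6-methyl-5,6-dihydro-2H-pyran-2-one | C[C@H]1CC=CC(=O)O1 | intermediate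
6 | (6S)-3,4-dibromo-6-methyltetrahydro-2H-pyran-2-one (trans-dibromide, C-3/C-4 diastereomers) | C[C@H]1CC(Br)C(Br)C(=O)O1 | intermediate
7 | (6S)-3-bromo-6-methyl-5,6-dihydro-2H-pyran-2-one | C[C@H]1CC=C(Br)C(=O)O1 | intermediate
8 | [1-(tert-butoxycarbonyl)-1H-pyrrol-2-yl]boronic acid | CC(C)(C)OC(=O)n1cccc1B(O)O | starting material
9 | tert-butyl 2-[(6S)-6-methyl-2-oxo-5,6-dihydro-2H-pyran-3-yl]-1H-pyrrole-1-carboxylate | C[C@H]1CC=C(c2cccn2C(=O)OC(C)(C)C)C(=O)O1 | intermediate
10 | but-3-en-1-ylmagnesium bromide | C=CCC[Mg]Br | starting material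
11 | tert-butyl 2-[(4S,6S)-4-(but-3-en-1-yl)-6-methyl-2-(trimethylsilyloxy)-5,6-dihydro-4H-pyran-3-yl]-1H-pyrrole-1-carboxylate | C[C@H]1C[C@H](CCC=C)C(c2cccn2C(=O)OC(C)(C)C)=C(O[Si](C)(C)C)O1 | intermediate
12 | tert-butyl 2-[(3S,4S,6S)-4-(but-3-en-1-yl)-6-methyl-2-oxotetrahydro-2H-pyran-3-yl]-1H-pyrrole-1-carboxylate | O=C1O[C@@H](C)C[C@H](CCC=C)[C@H]1c1cccn1C(=O)OC(C)(C)C | intermediate
13 | tert-butyl 2-bromo-5-[(3S,4S,6S)-4-(but-3-en-1-yl)-6-methyl-2-oxotetrahydro-2H-pyran-3-yl]-1H-pyrrole-1-carboxylate | O=C1O[C@@H](C)C[C@H](CCC=C)[C@H]1c1ccc(Br)n1C(=O)OC(C)(C)C | intermediate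
14 | pent-4-en-1-ylzinc bromide | C=CCCC[Zn]Br | starting material
15 | tert-butyl 2-[(3S,4S,6S)-4-(but-3-en-1-yl)-6-methyl-2-oxotetrahydro-2H-pyran-3-yl]-5-(pent-4-en-1-yl)-1H-pyrrole-1-carboxylate | O=C1O[C@@H](C)C[C@H](CCC=C)[C@H]1c1ccc(CCCC=C)n1C(=O)OC(C)(C)C | intermediate
16 | N-Boc ansa lactone with one ring alkene (E/Z mixture), (3S,4S,6S) | O=C2O[C@@H](C)C[C@@H]1CCC=CCCCc3ccc(n3C(=O)OC(C)(C)C)[C@H]12 | intermediate
17 | N-Boc ansa lactone, (3S,4S,6S)-6-methyltetrahydro-2H-pyran-2-one bridged C-3 (pyrrol-2-yl) to C-4 through pyrrole C-5 and (CH2)7 | O=C2O[C@@H](C)C[C@@H]1CCCCCCCc3ccc(n3C(=O)OC(C)(C)C)[C@H]12 | intermediate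
18 | tris(methylthio)methane | CSC(SC)SC | starting material
19 | (2R,3S,4S,6S)-2-hydroxy-2-[tris(methylsulfanyl)methyl] ansa pyran, N-Boc pyrrole | CSC(SC)(SC)[C@]2(O)O[C@@H](C)C[C@@H]1CCCCCCCc3ccc(n3C(=O)OC(C)(C)C)[C@H]12 | intermediate
20 | methyl (2R,3S,4S,6S)-2-hydroxy ansa pyran-2-carboxylate, N-Boc pyrrole | COC(=O)[C@]2(O)O[C@@H](C)C[C@@H]1CCCCCCCc3ccc(n3C(=O)OC(C)(C)C)[C@H]12 | intermediate
21 | azidotrimethylsilane | C[Si](C)(C)N=[N+]=[N-] | starting material
22 | methyl (2R,3S,4S,6S)-2-azido ansa pyran-2-carboxylate, N-Boc pyrrole | COC(=O)[C@]2(N=[N+]=[N-])O[C@@H](C)C[C@@H]1CCCCCCCc3ccc(n3C(=O)OC(C)(C)C)[C@H]12 | intermediate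
23 | thioacetic acid | CC(=O)S | starting material
24 | methyl (2R,3S,4S,6S)-2-azido ansa pyran-2-carboxylate, free pyrrole N–H | COC(=O)[C@]2(N=[N+]=[N-])O[C@@H](C)C[C@@H]1CCCCCCCc3ccc([nH]3)[C@H]12 | intermediate
25 | methyl (2R,3S,4S,6S)-2-acetamido ansa pyran-2-carboxylate, free pyrrole N–H | COC(=O)[C@]2(NC(C)=O)O[C@@H](C)C[C@@H]1CCCCCCCc3ccc([nH]3)[C@H]12 | intermediate
26 | spiro pyrrolidine-2,4-dione (tetramic acid) on the ansa pyran, spiro carbon R | O=C1CC(=O)N[C@]12O[C@@H](C)C[C@@H]1CCCCCCCc3ccc([nH]3)[C@H]12 | intermediate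
27 | spiro 4-methoxy-1,5-dihydro-2H-pyrrol-2-one on the ansa pyran | COC1=CC(=O)N[C@]12O[C@@H](C)C[C@@H]1CCCCCCCc3ccc([nH]3)[C@H]12 | intermediate
28 | spiro 3-methoxy-2H-pyrrol-5-yl trifluoromethanesulfonate on the ansa pyran | COC1=CC(OS(=O)(=O)C(F)(F)F)=N[C@]12O[C@@H](C)C[C@@H]1CCCCCCCc3ccc([nH]3)[C@H]12 | intermediate
29 | N-Boc premarineosin A (Boc on the bipyrrole N–H) | COC1=CC(c2cccn2C(=O)OC(C)(C)C)=N[C@]12O[C@@H](C)C[C@@H]1CCCCCCCc3ccc([nH]3)[C@H]12 | intermediate
30 | premarineosin A | COC1=CC(c2ccc[nH]2)=N[C@]12O[C@@H](C)C[C@@H]1CCCCCCCc3ccc([nH]3)[C@H]12 | target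

Total step count: 16. Longest linear sequence: 16 steps (the route is linear from 1).

Steps most likely to fail

Step 13. The acetyl C–H of the polyanion may not be removed cleanly, or the amidate may open the pyran irreversibly before the carbon enolate forms. The fallback sets out from azide 22 and returns at 26, building the same ring in the opposite order. A crossed Claisen condensation of the non-enolisable ester of 22 with the lithium enolate of methyl acetate (LDA, MeOAc, THF, −78 °C) gives the azido β-keto ester F1. Hydrogenation of the azide (H2, Pd/C, EtOAc) releases the anomeric amine, which lactamises at once onto the β-keto ester to the N-Boc-pyrrole tetramic acid F2. Catalytic NaOMe in MeOH then removes the carbamate to give 26.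

Step 11. Azide must enter syn to the axial C-6 methyl, so capture of the cation may be slow; loss of H-3 (elimination to the conjugated enol ether ester) or attack on the other face may then compete. The fallback sets out from 20 and returns at 25, using a Ritter reaction in place of azide and thioacid. Ionisation of 20 with TMSOTf in acetonitrile at −40 °C lets the solvent trap the cation as the axial nitrilium ion, and aqueous NaHCO3 hydrolyses it to the N-Boc acetamide F3. Unlike the azide, F3 can be equilibrated at C-2 with DBU through its ring-opened N-acylimine. Catalytic NaOMe in MeOH then gives 25.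

Step 9. The carbanion may deprotonate the acidic H-3 (α to the lactone and attached to the pyrrole) or attack the carbamate instead of adding to the carbonyl. The fallback sets out from 17 and returns at 22, using that enolisation instead of fighting it. KHMDS and (PhO)2P(O)Cl (THF–HMPA, −78 °C) give the ketene acetal diphenyl phosphate F4. Palladium-catalysed methoxycarbonylation (Pd(PPh3)4, CO, MeOH, Et3N) gives the enol ether ester F5. Acid-catalysed Markovnikov hydroazidation (TMSN3, MeOH, cat. TfOH, CH2Cl2, 0 °C) protonates C-3, reversibly and therefore trans to the C-4 chain, and adds azide at C-2 through the same oxocarbenium ion as in step 11, giving 22.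

Further compounds
F1 | step 13 | methyl 3-[(2R,3S,4S,6S)-2-azido ansa pyran-2-yl]-3-oxopropanoate, N-Boc pyrrole | COC(=O)CC(=O)[C@]2(N=[N+]=[N-])O[C@@H](C)C[C@@H]1CCCCCCCc3ccc(n3C(=O)OC(C)(C)C)[C@H]12
F2 | step 13 | spiro pyrrolidine-2,4-dione on the ansa pyran, N-Boc pyrrole | O=C1CC(=O)N[C@]12O[C@@H](C)C[C@@H]1CCCCCCCc3ccc(n3C(=O)OC(C)(C)C)[C@H]12
F3 | step 11 | methyl (2R,3S,4S,6S)-2-acetamido ansa pyran-2-carboxylate, N-Boc pyrrole | COC(=O)[C@]2(NC(C)=O)O[C@@H](C)C[C@@H]1CCCCCCCc3ccc(n3C(=O)OC(C)(C)C)[C@H]12
F4 | step 9 | (4S,6S) ansa 5,6-dihydro-4H-pyran-2-yl diphenyl phosphate (ketene acetal phosphate), N-Boc pyrrole | C[C@H]1C[C@@H]2CCCCCCCc3ccc(n3C(=O)OC(C)(C)C)C2=C(OP(=O)(Oc4ccccc4)Oc4ccccc4)O1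
F5 | step 9 | methyl (4S,6S) ansa 5,6-dihydro-4H-pyran-2-carboxylate (enol ether ester), N-Boc pyrrole | C[C@H]1C[C@@H]2CCCCCCCc3ccc(n3C(=O)OC(C)(C)C)C2=C(C(=O)OC)O1
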